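(All runs stem from a simulated flask from invented constants; noise was put on by code.)

Read at 20 h or at 50 s, the flask holds isomer of the product and target in some ratio, and two chemists dispute whether the time of reading changes that ratio.

| flask | substrate | remark | time |
|---|---|---|---|
| violet | 0.025 M | run made earlier |  |
| grey | 0.10 M | run made earlier |  |
| flask | 0.050 M |  | 20 h |

| run | time / h | isomer of the product / % | target / % |
|---|---|---|---|
| violet | 2.00 | 0 | 89 |
| violet | 4.00 | 2 | 87 |
| violet | 10.0 | 5 | 86 |
| violet | 25.0 | 5 | 86 |
| grey | 3.00 | 3 | 69 |
| grey | 8.00 | 1 | 67 |
| grey | 15.0 | 3 | 66 |
| grey | 25.0 | 2 | 68 |

(readings scatter by 2 percentage points)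

* share of isomer of the product in isomer of the product plus target at 50 s
* share of isomer of the product in isomer of the product plus target at 20 h

- percentages count the substrate that a species holds: one side product counts as two
- the analysis behind the earlier runs scatters by 2 percentage points, standard deviation
- what may be going on: substrate <-> other conformer; substrate -> target; other conformer -> isomer of the product; substrate + target -> side product

The first chemist holds a fixed split, Curtin–Hammett control: the two conformers feed their products in one ratio, so the share of isomer is the same at both times. He points to the mean shares read, 3.33% in the violet run at 0.025 M and 3.23% in the grey run at 0.10 M.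

The second chemist answers that the isomer readings, whose mean over both runs is 2.62%, each carry a scatter of 2 percentage points, while target plainly falls with the charge, so the share should climb as target is eaten. The grey run keeps a mean fraction 67.5% of its charge as target, which gives 4.81 M⁻¹ for the loss number, the fraction of the charge not found as target per fraction found as target, divided by the charge. For the flask at 0.050 M, this number keeps 80.6% as target, and with the mean isomer reading my own share at 20 h is 3.15%.

The forecast takes the second side, with 2% at 50 s and 3.3% at 20 h, a late value slightly apart from mine, on the ground that the fall of target “matches loss through substrate + target”.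

    substrate ⇌ other conformer (K = 0.0100, k = 0.320 s⁻¹)
    substrate → target (k = 0.00200 s⁻¹)
    other conformer → isomer of the product (k = 0.00400 s⁻¹)
    substrate + target → side product (k = 0.0100 M⁻¹ s⁻¹)

The flask gives 1.98% at 50 s and 2.18% at 20 h, so the share does rise, and the forecast holds at both times. The fixed split keeps the early region: with substrate + target struck out, the flask's share at 50 s stays 1.96%, and half of that step's turnover comes at 0.145 h. The flask's 1.78% of isomer with the loss number's 80.6% of target gives a share of 2.16%. For the neighbour charged with 0.030 M, the loss number keeps 87.4% as target where that flask holds 86.0%, and with its 1.84% of isomer gives 2.06% against its 2.10%.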